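## Structural features

The target is a 2,3,3a,5-tetrahydro-1-benzofuran-4,6-dione in which a six-membered carbocycle (ring A: C3a, C4, C5, C6, C7, C7a) is fused along C3a–C7a to a dihydrofuran (ring B: O1, C2, C3, C3a, C7a). O1–C7a=C7–C6=O is a vinylogous ester, C4 is a ketone held between the quaternary carbons C3a and C5 (gem-dimethyl), and C7 carries a (2R)-2-methylbutanoyl group. C3a (S) is a quaternary stereocentre bearing a prenyl group, and C2 (R) carries a 2-hydroxy-6-methylhept-5-en-2-yl chain whose carbinol carbon C1′ (S) is bonded directly to C2; C2 and C1′ are therefore contiguous oxygenated stereocentres, C3a stands 1,3 to C2 across ring B with the prenyl group cis to the C2 chain, and the acyl α-carbon is a remote fourth centre. Fragile elements are the two trisubstituted alkenes, the tertiary alcohol (which can close a six-membered enol ether on C7a in place of O1), the non-enolisable 1,3-dicarbonyl arrays around C3a and C5 (retro-Claisen cleavage by nucleophiles) and the epimerisable acyl α-centre. The real difficulty is stereochemical: a tertiary carbinol next to a secondary ether carbon with defined relative and absolute configuration, and a quaternary carbon whose configuration must be tied to them. The key step uses the fact that the C2–C1′ bond joins two oxygen-bearing carbons and separates the chain C2–C3–C3a–C7a (aldehyde level at C2, carboxyl level at C7a) from C1′ with its methyl group and the first two carbons of the side chain, which is the pattern of an aldehyde ester plus a γ-oxygenated γ-methyl allyl boron reagent. The lactone that forms afterwards contains exactly O1, C2, C3, C3a and C7a, so it is ring B at the lactone oxidation level and serves as the rigid template on which C3a is set.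

## Logic of the disconnections

**26 ⇒ 25.** Only the O–Si bond at C1′ is cut. The tertiary hydroxyl stays masked to the end so that it cannot compete with O1 for C7a or accept a migrating group. The forward step must remove a tertiary silyl ether without touching the alkenes, the vinylogous ester or the acyl α-centre.

**25 ⇒ 21 + 23.** The C7–C(acyl) bond is cut. C7 is the only C–H carbon of ring A, and the acyl α-centre is the most easily lost stereocentre, so it is attached last and meets one basic step only. This removes five carbons and one stereocentre; 23 comes from 22. The forward step needs metalation at C7 without attack on C4 or C6 and acylation without epimerisation.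

**21 ⇒ 19 (through 20).** The enol ether bond O1–C7a and the C7–C7a bond are cut. C7a is at the carboxyl oxidation level, so ring B of 21 is recognised as a γ-lactone, and C7 is the methyl group of a methyl ketone, the only enolisable site of 19. Ring A is reduced to an open diketone chain on a lactone that already holds all atoms of ring B. The forward step is a Claisen-type closure followed by re-closure through O1, not through the C1′ oxygen and not at C4.

**19 ⇒ 14 + 16 (through 18).** The C3a–C4 bond is cut. C3a is α to the lactone carbonyl, and this bond is made last at that carbon so that the incoming carbon enters anti to the C2 substituent, which leaves the prenyl group cis. The quaternary centre becomes a lactone enolate problem; 16 comes from 15. The forward step is an aldol between a tetrasubstituted enolate and an α-quaternary aldehyde, then a non-basic oxidation.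

**14 ⇒ 11 + 12.** The C3a–CH2 bond of the prenyl group is cut. A simple enolate alkylation suffices and the configuration of the new centre does not matter, because it is re-enolised.

**11 ⇒ 8 + 9.** The sp3–sp2 bond between the second and third chain carbons beyond C1′ is cut. This leaves a vinyl group on C1′, which is what an allyl transfer leaves behind. The forward step is a terminal hydroboration and a B-alkyl cross-coupling that tolerates a lactone.

**8 ⇒ 4 + 5 (through 6 and 7; key).** The C2–C1′ bond and the acyl C7a–O1 bond are cut. This is the only bond between the two oxygenated stereocentres, and both fragments are achiral four-carbon pieces. The forward step needs geometrically pure 4, a closed transition state and a catalyst that selects the aldehyde face, with the enol ether surviving the acid.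

**4 ⇒ 2 + 3, and 2 ⇒ 1.** The C–B bond (with one C–H) and then the O–Si bond are cut. The forward hydroboration must be 1,4, place boron on the unsubstituted terminus and deliver through the s-cis diene so that the alkene is (E).

**16 ⇒ 15 and 23 ⇒ 22.** Functional group interconversions only (alcohol to aldehyde, acid to acid chloride).

## Other disconnections considered

**Alternative 1:** The cut removes C4–C5–C6 as one unit by breaking C6–C7 and C3a–C4. Ring B with all its substituents and the acyl chain remains as the exocyclic vinylogous ester A1, and the three-carbon unit is the diacid chloride A2. In the forward key step A1 and A2 with a tertiary amine would first join at C7; deprotonation at C3a would then give an extended dienolate whose γ-carbon closes ring A on the second acid chloride, giving A3 (the same compound as 25).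
- In its favour: two C–C bonds, ring A and the quaternary centre come in one operation with the acyl chain already in place. A2 has no α-hydrogen and cannot form a ketene. The closure would occur anti to the C2 substituent, the sense required.
- Against it: after the first acylation the intermediate is an enolised tricarbonyl whose oxygen is a far better nucleophile than the hindered tertiary γ-carbon, so closure through oxygen to a pyrandione is the expected competitor. The acyl α-centre sits in a tricarbonyl system while amine base is present. A1 still needs the C2/C1′ pair and would have to be made from a lactone such as 14.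
- Comparison: structurally it uses the same ring-B-first logic and the same 1,3-induction from C2, so it is equal on the source of C3a control. Mechanistically it depends on C- over O-selectivity that nothing in the substrate secures, whereas the chosen aldol can only occur at carbon. On step economy it is better, by about three steps after the lactone stage.

**Alternative 2:** The cut is the C3a–C3 bond (with O1–C7a to be closed later), giving the prenylated acyl trione A4 and the bromo ketone A5, which derives from (S)-linalool A6. In the forward key step the enolate of A4, ion-paired with a chiral N-spiro binaphthyl ammonium cation under carbonate base, would displace bromide from A5 to give A7.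
- In its favour: it is the most convergent plan. A4 is a short-sequence acylphloroglucinol derivative, and A6 supplies C1′ with its complete chain, so no hydroboration or cross-coupling is needed. C3a would be set by the catalyst without a relay.
- Against it: the nucleophile is a highly delocalised, weakly basic tricarbonyl enolate that can alkylate on oxygen, and discrimination of the faces of such a flat anion by ion pairing is untested for this class. C2 remains to be created by reduction of a ketone next to the quaternary silyloxy carbon in a molecule with three other carbonyl groups. The acyl α-centre is exposed to base.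
- Comparison: structurally it sets C3a and C2 in separate events, while the chosen plan sets C2 and C1′ together and relays to C3a. Mechanistically an open ion pair is less predictable than a closed chair transition state followed by a rigid lactone template. On step count it is clearly better; its risk is concentrated in one selectivity without close analogy.

**Alternative 3:** The cut is the C3a–C4 bond, made by the anti aldol of the 3-prenyl lactone A8 (the same compound as 14) with aldehyde 16 to give A9 (the same compound as 18). The difference lies upstream: A8 would come from the lactone acid A10 of D-glutamic acid A11, with C2 taken from the chiral pool and C1′ built from the carboxyl group by two successive carbon nucleophile additions.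
- In its favour: the absolute configuration at C2 is purchased, no chiral catalyst or boron reagent is needed, and the aldol relay is the one the chosen plan also uses.
- Against it: C1′ must be set by 1,2-induction from C2 in an addition to a ketone flanked by a lactone oxygen, a poor chelating group, so the sense and level of induction are not secured. The organometallic additions must spare the lactone carbonyl. The unnatural amino acid series is required and several functional group steps precede the hindered tertiary silylation.
- Comparison: on the key aldol it is equal, since the step is identical. On certainty of the C2 configuration it is equal or better. On control of C1′ and on step count before the lactone stage the chosen plan is better, because one catalytic step sets both centres with relative configuration fixed by alkene geometry.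

Key step: step 3

Assumptions and remarks on the chemistry:
- Reading the target gives C2 = R, C3a = S, C1′ = S and the acyl α-carbon = R, so the (R)-acid 22 is required.
- 15 and 22 are taken as purchasable.
- The γ-lactone 8 is not a ring foreign to the target: its five atoms are O1, C2, C3, C3a and C7a of ring B. It is opened at C7a–O1 in step 9 and closed again there as the enol ether.
- The descriptor of the quaternary carbon changes from R (18, 19) to S (20 onward) only because the ranking of its carbonyl neighbours changes; no bond to it is broken.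
- The triethylsilyl group and the pinacol ester of 4 are kept as they are. A smaller silyl group would not last to step 12 and a larger one would be hard to remove from the tertiary position.

## Route

Step 1
Reactants: 1 but-3-en-2-one
Product: 2 triethyl(buta-1,3-dien-2-yloxy)silane
Conditions: Et3SiOTf, Et3N, Et2O, 0 °C
Reagents that add atoms: triethylsilyl trifluoromethanesulfonate, CC[Si](CC)(CC)OS(=O)(=O)C(F)(F)F
Why: Silyl enol ether formation by soft enolisation of the methyl ketone; O-silylation of the cross-conjugated enolate gives the 2-silyloxydiene.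

Step 2
Reactants: 2 triethyl(buta-1,3-dien-2-yloxy)silane; 3 pinacolborane
Product: 4 triethyl{[(2E)-4-(4,4,5,5-tetramethyl-1,3,2-dioxaborolan-2-yl)but-2-en-2-yl]oxy}silane
Conditions: Ni(cod)2 (2.5 mol%), PCy3 (2.5 mol%), toluene, rt
Reagents that add atoms: none
Why: Ni-catalysed 1,4-hydroboration of a 1,3-diene: the diene binds s-cis, hydrogen goes to C1 and boron to the unsubstituted terminus C4, so the new methyl group and CH2B end cis and the silyloxy group trans, which is the (E)-isomer.

Step 3
Reactants: 4 triethyl{[(2E)-4-(4,4,5,5-tetramethyl-1,3,2-dioxaborolan-2-yl)but-2-en-2-yl]oxy}silane; 5 methyl 4-oxobutanoate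
Product: 8 (5R)-5-[(2S)-2-(triethylsilyloxy)but-3-en-2-yl]dihydrofuran-2(3H)-one, via O-boryl adduct 6 (not isolated), via hydroxy ester 7 (not isolated)
Conditions: (S)-3,3′-bis(2,4,6-triisopropylphenyl)-1,1′-binaphthyl-2,2′-diyl hydrogen phosphate (5 mol%), 4 Å MS, toluene, −30 °C; aq. NaHCO3 work-up; then pyridinium p-toluenesulfonate (cat.), CH2Cl2, rt
Reagents that add atoms: none
Why: Boron of 4 binds the aldehyde oxygen of 5 and the γ-carbon is transferred with allylic transposition through a six-membered chair (Zimmerman–Traxler) transition state with the aldehyde chain equatorial, forming C2–C1′ and the borate 6. The closest known reaction types are the chiral phosphoric acid-catalysed allyl- and crotylboration of aldehydes with pinacol boronates and the γ-alkoxyallylboration that gives anti-1,2-diol derivatives. Relative configuration comes from the alkene geometry: the silyloxy group (trans to CH2B) is pseudo-equatorial and the methyl group pseudo-axial, so the two oxygens end anti and the methyl syn to the new hydroxyl, the (4R,5S) pair of 7. Absolute configuration comes from the catalyst, which hydrogen-bonds to the pseudo-axial boronate oxygen and to the formyl hydrogen; the (S)-acid is expected to open the Si face of 5 (the (R)-acid delivers to the Re face of simple aldehydes), giving R at C2, and the enantiomeric acid would be used if the sense proved opposite. After hydrolysis of 6, mild acid closes the γ-lactone by 5-exo-trig attack of the C2 hydroxyl on the ester carbonyl. The step needs aldehyde-over-ester chemoselectivity (allyl boronates do not add to esters), γ-attack (enforced by the cyclic transition state), retention of alkene geometry (no 1,3-boryl shift in pinacol esters at this temperature) and survival of the silyl enol ether, for which the bulky weak acid, sieves and low temperature are chosen.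

Step 4
Reactants: 8 (5R)-5-[(2S)-2-(triethylsilyloxy)but-3-en-2-yl]dihydrofuran-2(3H)-one; 9 1-bromo-2-methylprop-1-ene
Product: 11 (5R)-5-[(2S)-6-methyl-2-(triethylsilyloxy)hept-5-en-2-yl]dihydrofuran-2(3H)-one, via B-alkyl borane 10 (not isolated)
Conditions: 9-borabicyclo[3.3.1]nonane (1.3 equiv), THF, 0 °C → rt; then 9, PdCl2(dppf) (5 mol%), AsPh3 (5 mol%), K3PO4 (aq.), DMF, rt
Reagents that add atoms: none
Why: Anti-Markovnikov hydroboration of the monosubstituted alkene followed by B-alkyl Suzuki–Miyaura coupling with the vinyl bromide. The lactone and the tertiary silyl ether are inert to the borane at room temperature and to aqueous phosphate, boron sits γ to the silyloxy carbon so β-elimination is impossible, and no stereocentre is touched.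

Step 5
Reactants: 11 (5R)-5-[(2S)-6-methyl-2-(triethylsilyloxy)hept-5-en-2-yl]dihydrofuran-2(3H)-one; 12 1-bromo-3-methylbut-2-ene
Product: 14 (3S,5R)-3-(3-methylbut-2-en-1-yl)-5-[(2S)-6-methyl-2-(triethylsilyloxy)hept-5-en-2-yl]dihydrofuran-2(3H)-one (3,5-trans isomer expected as the major one; the 3R epimer is carried along), via lithium enolate 13 (not isolated)
Conditions: LiN(iPr)2 (1.05 equiv), THF, −78 °C; then 12, −78 → −30 °C
Reagents that add atoms: none
Why: Lactone enolate alkylation (SN2 at the primary allylic bromide). The new centre is re-enolised in step 7, so both epimers are usable.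

Step 6
Reactants: 15 4-hydroxy-3,3-dimethylbutan-2-one
Product: 16 2,2-dimethyl-3-oxobutanal
Conditions: Dess–Martin periodinane, CH2Cl2, 0 °C → rt; distillation
Reagents that add atoms: none
Why: Dess–Martin oxidation of a primary alcohol; the aldehyde has no α-hydrogen, so it cannot enolise or self-condense.

Step 7
Reactants: 14 (3S,5R)-3-(3-methylbut-2-en-1-yl)-5-[(2S)-6-methyl-2-(triethylsilyloxy)hept-5-en-2-yl]dihydrofuran-2(3H)-one; 16 2,2-dimethyl-3-oxobutanal
Product: 18 (3R,5R)-3-(1-hydroxy-2,2-dimethyl-3-oxobutyl)-3-(3-methylbut-2-en-1-yl)-5-[(2S)-6-methyl-2-(triethylsilyloxy)hept-5-en-2-yl]dihydrofuran-2(3H)-one (both carbinol epimers), via lithium enolate 17 (not isolated)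
Conditions: LiN(iPr)2 (1.1 equiv), THF, −78 °C; then 16, −78 °C; AcOH quench at −78 °C
Reagents that add atoms: none
Why: Aldol addition of a tetrasubstituted lithium lactone enolate to a non-enolisable aldehyde. The bulky C5 substituent shields one face of the planar enolate, so the aldehyde should add anti to it (1,3-induction), placing C4 trans and the prenyl group cis to the C2 chain, as in the target. Aldehyde addition should outpace proton transfer from the methyl ketone at −78 °C, and the carbinol centre is removed in step 8.

Step 8
Reactants: 18 (3R,5R)-3-(1-hydroxy-2,2-dimethyl-3-oxobutyl)-3-(3-methylbut-2-en-1-yl)-5-[(2S)-6-methyl-2-(triethylsilyloxy)hept-5-en-2-yl]dihydrofuran-2(3H)-one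
Product: 19 (3R,5R)-3-(2,2-dimethyl-3-oxobutanoyl)-3-(3-methylbut-2-en-1-yl)-5-[(2S)-6-methyl-2-(triethylsilyloxy)hept-5-en-2-yl]dihydrofuran-2(3H)-one
Conditions: Dess–Martin periodinane, CH2Cl2, 0 °C → rt
Reagents that add atoms: none
Why: Dess–Martin oxidation of a hindered secondary alcohol under non-basic conditions, which avoids retro-aldol cleavage; both carbinol epimers converge and no stereocentre is affected.

Step 9
Reactants: 19 (3R,5R)-3-(2,2-dimethyl-3-oxobutanoyl)-3-(3-methylbut-2-en-1-yl)-5-[(2S)-6-methyl-2-(triethylsilyloxy)hept-5-en-2-yl]dihydrofuran-2(3H)-one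
Product: 21 (2R,3aS)-5,5-dimethyl-3a-(3-methylbut-2-en-1-yl)-2-[(2S)-6-methyl-2-(triethylsilyloxy)hept-5-en-2-yl]-2,3,3a,5-tetrahydro-1-benzofuran-4,6-dione, via hydroxy trione 20 (not isolated)
Conditions: LiN(SiMe3)2 (1.05 equiv), THF, −78 → 0 °C; AcOH (1.1 equiv); then pyridinium p-toluenesulfonate (cat.), 4 Å MS, toluene, 60 °C
Reagents that add atoms: none
Why: Intramolecular Claisen (Dieckmann-type) condensation: C7 is the only enolisable carbon of 19 and its enolate closes ring A on the lactone carbonyl C7a (6-exo-trig), freeing the C2 oxygen, which is protonated at once by the new 1,3-dione because only one equivalent of base is present. Mild acid then closes ring B by addition–elimination of the C2 hydroxyl at C7a (vinylogous ester formation); the C2–O bond and the bonds of C3a are never broken, so both centres are retained. The competing hemiketal at C4 cannot lose water and reverts, and the silylated C1′ oxygen cannot form the six-membered enol ether.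

Step 10
Reactants: 22 (2R)-2-methylbutanoic acid
Product: 23 (2R)-2-methylbutanoyl chloride
Conditions: (COCl)2, N,N-dimethylformamide (cat.), CH2Cl2, 0 °C → rt; used directly
Reagents that add atoms: oxalyl chloride, ClC(=O)C(Cl)=O
Why: Acid chloride formation under formamide catalysis with no base present, conditions under which the α-stereocentre should be retained.

Step 11
Reactants: 21 (2R,3aS)-5,5-dimethyl-3a-(3-methylbut-2-en-1-yl)-2-[(2S)-6-methyl-2-(triethylsilyloxy)hept-5-en-2-yl]-2,3,3a,5-tetrahydro-1-benzofuran-4,6-dione; 23 (2R)-2-methylbutanoyl chloride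
Product: 25 (2R,3aS)-5,5-dimethyl-7-[(2R)-2-methylbutanoyl]-3a-(3-methylbut-2-en-1-yl)-2-[(2S)-6-methyl-2-(triethylsilyloxy)hept-5-en-2-yl]-2,3,3a,5-tetrahydro-1-benzofuran-4,6-dione, via vinyllithium 24 (not isolated)
Conditions: lithium 2,2,6,6-tetramethylpiperidide (1.1 equiv), THF, −78 °C; then cannulated into 23 (2 equiv), THF, −78 °C
Reagents that add atoms: none
Why: Vinylic deprotonation of a β-alkoxy enone (C7–H is the only acidic C–H because C3a and C5 are quaternary) by a hindered lithium amide, then C-acylation of the vinyllithium by the acid chloride. Inverse addition to excess 23 at −78 °C limits enolisation of the new ketone and so protects the (R) centre; the C4 ketone is shielded by two quaternary neighbours.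

Step 12
Reactants: 25 (2R,3aS)-5,5-dimethyl-7-[(2R)-2-methylbutanoyl]-3a-(3-methylbut-2-en-1-yl)-2-[(2S)-6-methyl-2-(triethylsilyloxy)hept-5-en-2-yl]-2,3,3a,5-tetrahydro-1-benzofuran-4,6-dione
Product: 26 (2R,3aS)-2-[(2S)-2-hydroxy-6-methylhept-5-en-2-yl]-5,5-dimethyl-7-[(2R)-2-methylbutanoyl]-3a-(3-methylbut-2-en-1-yl)-2,3,3a,5-tetrahydro-1-benzofuran-4,6-dione
Conditions: HF·pyridine, pyridine, THF, 0 °C → rt
Reagents that add atoms: none
Why: Fluoride-mediated cleavage of the tertiary silyl ether under buffered conditions that should leave the alkenes, the vinylogous ester and the acyl α-centre untouched.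

## Compound list

1 | but-3-en-2-one | CC(=O)C=C | starting material
2 | triethyl(buta-1,3-dien-2-yloxy)silane | C=CC(=C)O[Si](CC)(CC)CC | intermediate
3 | pinacolborane (4,4,5,5-tetramethyl-1,3,2-dioxaborolane) | B1OC(C)(C)C(C)(C)O1 | starting material
4 | triethyl{[(2E)-4-(4,4,5,5-tetramethyl-1,3,2-dioxaborolan-2-yl)but-2-en-2-yl]oxy}silane | CC[Si](CC)(CC)O/C(C)=C/CB1OC(C)(C)C(C)(C)O1 | intermediate
5 | methyl 4-oxobutanoate | COC(=O)CCC=O | starting material
6 | methyl (4R,5S)-5-methyl-4-[(4,4,5,5-tetramethyl-1,3,2-dioxaborolan-2-yl)oxy]-5-(triethylsilyloxy)hept-6-enoate | COC(=O)CC[C@@H](OB1OC(C)(C)C(C)(C)O1)[C@@](C)(O[Si](CC)(CC)CC)C=C | intermediate (not isolated)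
7 | methyl (4R,5S)-4-hydroxy-5-methyl-5-(triethylsilyloxy)hept-6-enoate | COC(=O)CC[C@@H](O)[C@@](C)(O[Si](CC)(CC)CC)C=C | intermediate (not isolated)
8 | (5R)-5-[(2S)-2-(triethylsilyloxy)but-3-en-2-yl]dihydrofuran-2(3H)-one | O1[C@@H]([C@@](C)(O[Si](CC)(CC)CC)C=C)CCC1=O | intermediate
9 | 1-bromo-2-methylprop-1-ene | CC(C)=CBr | starting material
10 | (5R)-5-[(2S)-4-(9-borabicyclo[3.3.1]nonan-9-yl)-2-(triethylsilyloxy)butan-2-yl]dihydrofuran-2(3H)-one | O1[C@@H]([C@@](C)(O[Si](CC)(CC)CC)CCB2C3CCCC2CCC3)CCC1=O | intermediate (not isolated)
11 | (5R)-5-[(2S)-6-methyl-2-(triethylsilyloxy)hept-5-en-2-yl]dihydrofuran-2(3H)-one | O1[C@@H]([C@@](C)(O[Si](CC)(CC)CC)CCC=C(C)C)CCC1=O | intermediate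
12 | 1-bromo-3-methylbut-2-ene | CC(C)=CCBr | starting material
13 | lithium (5R)-5-[(2S)-6-methyl-2-(triethylsilyloxy)hept-5-en-2-yl]-4,5-dihydrofuran-2-olate | [Li]OC1=CC[C@@H](O1)[C@@](C)(O[Si](CC)(CC)CC)CCC=C(C)C | intermediate (not isolated)
14 | (3S,5R)-3-(3-methylbut-2-en-1-yl)-5-[(2S)-6-methyl-2-(triethylsilyloxy)hept-5-en-2-yl]dihydrofuran-2(3H)-one (with its 3R epimer) | O=C1O[C@@H]([C@@](C)(O[Si](CC)(CC)CC)CCC=C(C)C)C[C@@H]1CC=C(C)C | intermediate
15 | 4-hydroxy-3,3-dimethylbutan-2-one | CC(=O)C(C)(C)CO | starting material
16 | 2,2-dimethyl-3-oxobutanal | CC(=O)C(C)(C)C=O | intermediate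
17 | lithium (5R)-3-(3-methylbut-2-en-1-yl)-5-[(2S)-6-methyl-2-(triethylsilyloxy)hept-5-en-2-yl]-4,5-dihydrofuran-2-olate | [Li]OC1=C(CC=C(C)C)C[C@@H](O1)[C@@](C)(O[Si](CC)(CC)CC)CCC=C(C)C | intermediate (not isolated)
18 | (3R,5R)-3-(1-hydroxy-2,2-dimethyl-3-oxobutyl)-3-(3-methylbut-2-en-1-yl)-5-[(2S)-6-methyl-2-(triethylsilyloxy)hept-5-en-2-yl]dihydrofuran-2(3H)-one (carbinol epimers) | O=C1O[C@@H]([C@@](C)(O[Si](CC)(CC)CC)CCC=C(C)C)C[C@]1(CC=C(C)C)C(O)C(C)(C)C(C)=O | intermediate
19 | (3R,5R)-3-(2,2-dimethyl-3-oxobutanoyl)-3-(3-methylbut-2-en-1-yl)-5-[(2S)-6-methyl-2-(triethylsilyloxy)hept-5-en-2-yl]dihydrofuran-2(3H)-one | O=C1O[C@@H]([C@@](C)(O[Si](CC)(CC)CC)CCC=C(C)C)C[C@]1(CC=C(C)C)C(=O)C(C)(C)C(C)=O | intermediate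
20 | (2S)-2-[(2R,3S)-2-hydroxy-3,7-dimethyl-3-(triethylsilyloxy)oct-6-en-1-yl]-4,4-dimethyl-2-(3-methylbut-2-en-1-yl)cyclohexane-1,3,5-trione | O[C@@H]([C@@](C)(O[Si](CC)(CC)CC)CCC=C(C)C)C[C@]1(CC=C(C)C)C(=O)C(C)(C)C(=O)CC1=O | intermediate (not isolated)
21 | (2R,3aS)-5,5-dimethyl-3a-(3-methylbut-2-en-1-yl)-2-[(2S)-6-methyl-2-(triethylsilyloxy)hept-5-en-2-yl]-2,3,3a,5-tetrahydro-1-benzofuran-4,6-dione | O=C1C=C2O[C@@H]([C@@](C)(O[Si](CC)(CC)CC)CCC=C(C)C)C[C@]2(CC=C(C)C)C(=O)C1(C)C | intermediate
22 | (2R)-2-methylbutanoic acid | CC[C@@H](C)C(O)=O | starting material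
23 | (2R)-2-methylbutanoyl chloride | CC[C@@H](C)C(Cl)=O | intermediate
24 | 7-lithio derivative of 21 | [Li]C1=C2O[C@@H]([C@@](C)(O[Si](CC)(CC)CC)CCC=C(C)C)C[C@]2(CC=C(C)C)C(=O)C(C)(C)C1=O | intermediate (not isolated)
25 | (2R,3aS)-5,5-dimethyl-7-[(2R)-2-methylbutanoyl]-3a-(3-methylbut-2-en-1-yl)-2-[(2S)-6-methyl-2-(triethylsilyloxy)hept-5-en-2-yl]-2,3,3a,5-tetrahydro-1-benzofuran-4,6-dione | CC[C@@H](C)C(=O)C1=C2O[C@@H]([C@@](C)(O[Si](CC)(CC)CC)CCC=C(C)C)C[C@]2(CC=C(C)C)C(=O)C(C)(C)C1=O | intermediate
26 | (2R,3aS)-2-[(2S)-2-hydroxy-6-methylhept-5-en-2-yl]-5,5-dimethyl-7-[(2R)-2-methylbutanoyl]-3a-(3-methylbut-2-en-1-yl)-2,3,3a,5-tetrahydro-1-benzofuran-4,6-dione | CC[C@@H](C)C(=O)C1=C2O[C@@H]([C@@](C)(O)CCC=C(C)C)C[C@]2(CC=C(C)C)C(=O)C(C)(C)C1=O | target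

## Step count and least certain steps

Total step count: 12. Longest linear sequence: 10 steps (steps 1, 2, 3, 4, 5, 7, 8, 9, 11, 12).

**Step 3 (key step).** The γ,γ-disubstituted pinacol boronate must place its methyl group axial in the chair, so the addition may be slow. That gives time for loss of the silyl enol ether by protonation or silyl transfer to the catalyst, and for a poorly discriminated background addition that lowers the enantiomeric purity.
Fallback (sets out from 5, returns at 8): the C2–C1′ pair is made by anti-dioxygenation of an (E)-trisubstituted alkene.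
- Wittig reaction of 5 with Ph3P=C(CH3)CHO should give the (E)-enal F1.
- Luche reduction (NaBH4, CeCl3·7H2O) gives the (E)-allylic alcohol F2.
- Sharpless asymmetric epoxidation with Ti(OiPr)4, L-(+)-diethyl tartrate and tBuOOH should give the (2S,3S)-epoxy alcohol F3.
- Acid-promoted 5-exo opening of the epoxide at its secondary carbon by the ester carbonyl (inversion there, retention at the quaternary carbon) gives the diol lactone F4.
- Dess–Martin oxidation of the primary alcohol gives the hydroxy aldehyde F5, which has no α-hydrogen and cannot epimerise.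
- Silylation (Et3SiOTf, 2,6-lutidine) gives the silyloxy aldehyde F6, and methylenation with Ph3P=CH2 returns 8.

**Step 2.** Boron may be delivered to the wrong terminus of the diene (next to the silyloxy carbon), the alkene geometry may erode, or the electron-rich diene may inhibit the catalyst. Any geometric impurity becomes the C1′ epimer in step 3.

**Step 7.** The aldol joins a tetrasubstituted enolate to an α-quaternary aldehyde. Reversal of the congested addition on warming, proton transfer from the methyl ketone of 16 to the enolate, and incomplete face selection are the likely failures.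
Fallback (sets out from 14, returns at 18): C4 is introduced as a one-carbon unit and the hindered C4–C5 bond is made separately. Enolate 17 is trapped with monomeric formaldehyde to give the 3-hydroxymethyl lactone F7, again anti to the C5 substituent. Dess–Martin oxidation gives the non-enolisable 3-formyl lactone F8. A SmI2-mediated Reformatsky-type addition of 3-bromo-3-methylbutan-2-one then forms C4–C5 and returns 18 as its carbinol epimers.

**Step 9.** The alkoxide released at C2 sits next to the tertiary silyl ether, so migration of the silyl group to the secondary oxygen (followed by closure through the wrong oxygen) is possible. Alkoxide attack on the non-enolisable 1,3-dicarbonyl units could also cause retro-Claisen cleavage.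
Fallback (sets out from 19, returns at 21): the C7–C7a bond is made by an intramolecular Wittig olefination of the lactone carbonyl, so that no alkoxide is set free at C2. Soft enolisation (Me3SiOTf, Et3N) gives the trimethylsilyl enol ether F9, N-bromosuccinimide the bromomethyl ketone F10, and PPh3 followed by Et3N the stabilised phosphorane F11. Heating in toluene should close ring A directly to the enol ether 21.

**Step 11.** Epimerisation of the acyl α-centre (ketene formation from 23 by excess amide, or enolisation of the product by unreacted vinyllithium), incomplete metalation, and addition of the vinyllithium to a ring carbonyl are the likely failures.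
Fallback (sets out from 21, returns at 25): iodination at C7 (I2, pyridine, CH2Cl2) gives the 7-iodo compound F12. Iodine–magnesium exchange (iPrMgCl·LiCl, −78 °C), transmetalation with ZnCl2 and Pd(PPh3)4-catalysed Negishi acylation with 23 give 25 without a strong amide base meeting the acid chloride.

## Further compounds

F1 | step 3 | methyl (4E)-5-methyl-6-oxohex-4-enoate | COC(=O)CC/C=C(\C)C=O
F2 | step 3 | methyl (4E)-6-hydroxy-5-methylhex-4-enoate | COC(=O)CC/C=C(\C)CO
F3 | step 3 | methyl 3-[(2S,3S)-3-(hydroxymethyl)-3-methyloxiran-2-yl]propanoate | COC(=O)CC[C@@H]1O[C@@]1(C)CO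
F4 | step 3 | (5R)-5-[(2S)-1,2-dihydroxypropan-2-yl]dihydrofuran-2(3H)-one | O1[C@@H]([C@@](C)(O)CO)CCC1=O
F5 | step 3 | (2R)-2-hydroxy-2-[(2R)-5-oxooxolan-2-yl]propanal | O1[C@@H]([C@@](C)(O)C=O)CCC1=O
F6 | step 3 | (2R)-2-[(2R)-5-oxooxolan-2-yl]-2-(triethylsilyloxy)propanal | O1[C@@H]([C@@](C)(O[Si](CC)(CC)CC)C=O)CCC1=O
F7 | step 7 | (3R,5R)-3-(hydroxymethyl)-3-(3-methylbut-2-en-1-yl)-5-[(2S)-6-methyl-2-(triethylsilyloxy)hept-5-en-2-yl]dihydrofuran-2(3H)-one | O=C1O[C@@H]([C@@](C)(O[Si](CC)(CC)CC)CCC=C(C)C)C[C@]1(CC=C(C)C)CO
F8 | step 7 | (3R,5R)-3-(3-methylbut-2-en-1-yl)-5-[(2S)-6-methyl-2-(triethylsilyloxy)hept-5-en-2-yl]-2-oxooxolane-3-carbaldehyde | O=C1O[C@@H]([C@@](C)(O[Si](CC)(CC)CC)CCC=C(C)C)C[C@]1(CC=C(C)C)C=O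
F9 | step 9 | (3R,5R)-3-[2,2-dimethyl-3-(trimethylsilyloxy)but-3-enoyl]-3-(3-methylbut-2-en-1-yl)-5-[(2S)-6-methyl-2-(triethylsilyloxy)hept-5-en-2-yl]dihydrofuran-2(3H)-one | O=C1O[C@@H]([C@@](C)(O[Si](CC)(CC)CC)CCC=C(C)C)C[C@]1(CC=C(C)C)C(=O)C(C)(C)C(=C)O[Si](C)(C)C
F10 | step 9 | (3R,5R)-3-(4-bromo-2,2-dimethyl-3-oxobutanoyl)-3-(3-methylbut-2-en-1-yl)-5-[(2S)-6-methyl-2-(triethylsilyloxy)hept-5-en-2-yl]dihydrofuran-2(3H)-one | O=C1O[C@@H]([C@@](C)(O[Si](CC)(CC)CC)CCC=C(C)C)C[C@]1(CC=C(C)C)C(=O)C(C)(C)C(=O)CBr
F11 | step 9 | (3R,5R)-3-[2,2-dimethyl-3-oxo-4-(triphenyl-λ5-phosphanylidene)butanoyl]-3-(3-methylbut-2-en-1-yl)-5-[(2S)-6-methyl-2-(triethylsilyloxy)hept-5-en-2-yl]dihydrofuran-2(3H)-one | O=C1O[C@@H]([C@@](C)(O[Si](CC)(CC)CC)CCC=C(C)C)C[C@]1(CC=C(C)C)C(=O)C(C)(C)C(=O)C=P(c1ccccc1)(c1ccccc1)c1ccccc1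
F12 | step 11 | (2R,3aS)-7-iodo-5,5-dimethyl-3a-(3-methylbut-2-en-1-yl)-2-[(2S)-6-methyl-2-(triethylsilyloxy)hept-5-en-2-yl]-2,3,3a,5-tetrahydro-1-benzofuran-4,6-dione | IC1=C2O[C@@H]([C@@](C)(O[Si](CC)(CC)CC)CCC=C(C)C)C[C@]2(CC=C(C)C)C(=O)C(C)(C)C1=O
A1 | alternative 1 | (3R)-3-methyl-1-[(5R)-3-(3-methylbut-2-en-1-yl)-5-[(2S)-6-methyl-2-(triethylsilyloxy)hept-5-en-2-yl]oxolan-2-ylidene]pentan-2-one (ring C3 and alkene geometry undefined) | CC[C@@H](C)C(=O)C=C1O[C@@H]([C@@](C)(O[Si](CC)(CC)CC)CCC=C(C)C)CC1CC=C(C)C
A2 | alternative 1 | 2,2-dimethylpropanedioyl dichloride | CC(C)(C(Cl)=O)C(Cl)=O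
A3 | alternative 1 | triethylsilyl ether of the target (identical with 25) | CC[C@@H](C)C(=O)C1=C2O[C@@H]([C@@](C)(O[Si](CC)(CC)CC)CCC=C(C)C)C[C@]2(CC=C(C)C)C(=O)C(C)(C)C1=O
A4 | alternative 2 | 3,5-dihydroxy-4,4-dimethyl-2-[(2R)-2-methylbutanoyl]-6-(3-methylbut-2-en-1-yl)cyclohexa-2,5-dien-1-one | CC[C@@H](C)C(=O)C1=C(O)C(C)(C)C(O)=C(CC=C(C)C)C1=O
A5 | alternative 2 | (3S)-1-bromo-3,7-dimethyl-3-(triethylsilyloxy)oct-6-en-2-one | BrCC(=O)[C@@](C)(O[Si](CC)(CC)CC)CCC=C(C)C
A6 | alternative 2 | (3S)-3,7-dimethylocta-1,6-dien-3-ol ((S)-linalool) | C=C[C@@](C)(O)CCC=C(C)C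
A7 | alternative 2 | (6S)-6-[(3S)-3,7-dimethyl-2-oxo-3-(triethylsilyloxy)oct-6-en-1-yl]-5-hydroxy-2,2-dimethyl-4-[(2R)-2-methylbutanoyl]-6-(3-methylbut-2-en-1-yl)cyclohex-4-ene-1,3-dione | CC[C@@H](C)C(=O)C1=C(O)[C@](CC=C(C)C)(CC(=O)[C@@](C)(O[Si](CC)(CC)CC)CCC=C(C)C)C(=O)C(C)(C)C1=O
A8 | alternative 3 | (3S,5R)-3-(3-methylbut-2-en-1-yl)-5-[(2S)-6-methyl-2-(triethylsilyloxy)hept-5-en-2-yl]dihydrofuran-2(3H)-one (identical with 14) | O=C1O[C@@H]([C@@](C)(O[Si](CC)(CC)CC)CCC=C(C)C)C[C@@H]1CC=C(C)C
A9 | alternative 3 | (3R,5R)-3-(1-hydroxy-2,2-dimethyl-3-oxobutyl)-3-(3-methylbut-2-en-1-yl)-5-[(2S)-6-methyl-2-(triethylsilyloxy)hept-5-en-2-yl]dihydrofuran-2(3H)-one (identical with 18) | O=C1O[C@@H]([C@@](C)(O[Si](CC)(CC)CC)CCC=C(C)C)C[C@]1(CC=C(C)C)C(O)C(C)(C)C(C)=O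
A10 | alternative 3 | (2R)-5-oxooxolane-2-carboxylic acid | O1[C@@H](C(O)=O)CCC1=O
A11 | alternative 3 | D-glutamic acid | N[C@H](CCC(O)=O)C(O)=O
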